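I had no constants for this chemistry, so I read one from the two earlier runs before reckoning the two new flasks.

common to all: gas phase 1.7 mM (held)
- north-west: substrate 8.7 mM; run made earlier
- south-west: substrate 23 mM; run made earlier
- epsilon: substrate 30 mM; time 10 h
- theta: substrate 10 mM; time 2.5 h

| north-west: time / h | north-west: product / % | south-west: time / h | south-west: product / % |
|---|---|---|---|
| 0.500 | 10 | 0.200 | 2 |
| 1.00 | 14 | 0.667 | 10 |
| 1.50 | 19 | 1.33 | 14 |
| 2.00 | 23 | 2.00 | 23 |
| 2.50 | 31 | 2.50 | 28 |

(standard deviation of a reading: 1.5 percentage points)

- at the start none of the gas is dissolved
- what was read earlier has a scatter of 1.5 percentage points, one standard deviation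
- what may be going on: gas phase <-> dissolved gas; substrate + dissolved gas -> product; dissolved gas <-> dormant form

- the flask that ends with the higher amount of product, in percent of the substrate charged, or "neither" when 2 percentage points or less lies between them (epsilon / theta / neither)
- final product, as a percentage of the substrate charged, in epsilon
- final product, as a percentage of the substrate charged, in theta

The south-west run held 2.64 times the substrate of the north-west run, yet at 2.00 h both read 23% product. I read this as a pseudo-first-order reaction, with c(dissolved gas) steady, and so I counted half-lives. From each run I took the last reading, counted what was not product as substrate left, and divided the natural logarithm of one over that fraction by the time. The north-west reading gave 0.148 /h, a half-life of 4.67 h, and the south-west reading gave 0.131 /h, a half-life of 5.28 h.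

These two ways parted a little, so I asked which one cheated. Their last readings differ by 3 percentage points, and the difference of two readings with this scatter has a standard deviation of 2.1 points. The gap stays within two such standard deviations, so I blamed neither run and took the mean constant. That gave a reading of the substrate half-life, the time in which the substrate falls to half of what stood before, of 4.95 h.

Epsilon, at 10 h, then counted 2.02 half-lives, which reckoned to 75.3% product. Theta, at 2.5 h, counted 0.505 half-lives, which reckoned to 29.5%, so I expected epsilon to end higher than theta.

The forecast named epsilon, with 73% (58% to 81%) for epsilon and 29.5% (26% to 33%) for theta. Its epsilon figure stood lower than mine, for it said “so I lean a little lower”. Its theta figure matched mine.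

The flasks gave 74.7% in epsilon and 29.7% in theta, so epsilon ended higher.

    gas phase ⇌ dissolved gas, rate k1*(csat - [dissolved gas]) (kL = 11.5 /h)
    substrate + dissolved gas → product (k = 93.9 /M/h)
    dissolved gas ⇌ dormant form (K = 2.80, k = 0.347 /h)

A flask with the substrate charge of epsilon, read at the 2.5 h of theta, gave 26.9%, less than theta's 29.7%, so with both read at that time the order of the two charges turned round. Theta read at 4.0 h counts 0.808 half-lives, which reckons to 42.9% product, and that flask held 43.8%.

(Readings and results are calculated on assumed constants, and the scatter is random.)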